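**Retrosynthetic overview**
- The acrolein is carried as its dimethyl acetal, and both isovalerates go on together; the last two steps are bis-acylation and acetal hydrolysis.
- C=CH2 is cut back to C=O (methylenation with Cp2TiMe2, made in its own short branch); the resulting α-aryloxy ketone is the aldol donor.
- Key disconnection: C2–C3 of the dihydrofuran ring (the only ring formed) by an L-proline-catalysed intramolecular aldol of a keto aldehyde, setting both ring stereocentres cis.
- The keto aldehyde is cut at ArO–CH2 (Williamson union) into fragment A, a salicylaldehyde carrying the (R)-1-silyloxyethyl group, and fragment B, 1-iodo-3,3-dimethoxypropan-2-one.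
- Fragment A comes from 4'-acetoxyacetophenone (asymmetric transfer hydrogenation, silylation, ortho-formylation); fragment B from 1,1-dimethoxyacetone (enol silane, bromination, halide exchange).

Assumption: the proline aldol follows the usual hydrogen-bonded (E)-anti-enamine model, which predicts the (2S,3R)-cis aldol from L-proline; if the antipodal ring series is found, D-proline is used with no other change.

**Step 1**
Reactants: 1 4-acetylphenyl acetate (4'-acetoxyacetophenone)
Product: 2 4-[(1R)-1-hydroxyethyl]phenyl acetate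
Conditions: RuCl(p-cymene)[(R,R)-TsDPEN] (0.5 mol %), HCO2H/Et3N (5:2), 28 °C
Reagents that add atoms: none
Why: Noyori asymmetric transfer hydrogenation; the (R,R)-catalyst delivers hydride to the Si face of the aryl methyl ketone and sets the benzylic (R) centre, while the aryl acetate keeps the ketone electron-poor and is untouched.

**Step 2**
Reactants: 2 4-[(1R)-1-hydroxyethyl]phenyl acetate
Product: 4 4-[(1R)-1-(tert-butyldimethylsilyloxy)ethyl]phenol, via silyl ether acetate 3 (not isolated)
Conditions: tBuMe2SiCl, imidazole, DMF, rt; then K2CO3 (0.3 equiv), MeOH, 0 °C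
Reagents that add atoms: tert-butyldimethylsilyl chloride, CC(C)(C)[Si](C)(C)Cl
Why: Silyl ether formation followed by base-catalysed transesterification of the aryl acetate, which is far faster than cleavage of the secondary alkyl silyl ether; the stereocentre is not involved.

**Step 3**
Reactants: 4 4-[(1R)-1-(tert-butyldimethylsilyloxy)ethyl]phenol
Product: 5 5-[(1R)-1-(tert-butyldimethylsilyloxy)ethyl]-2-hydroxybenzaldehyde
Conditions: MgCl2, Et3N, (CH2O)n, MeCN, reflux
Reagents that add atoms: paraformaldehyde (as formaldehyde), C=O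
Why: Casiraghi–Skattebøl ortho-formylation; the magnesium phenoxide is hydroxymethylated only ortho to oxygen and a second formaldehyde oxidises the salicyl alkoxide by Oppenauer-type hydride transfer, which is why the benzylic alcohol is silylated first.

**Step 4**
Reactants: 6 1,1-dimethoxypropan-2-one
Product: 8 (3,3-dimethoxyprop-1-en-2-yl)oxy(trimethyl)silane, via lithium enolate 7 (not isolated)
Conditions: LiN(iPr)2, THF, −78 °C; then Me3SiCl
Reagents that add atoms: chlorotrimethylsilane, C[Si](C)(C)Cl
Why: Kinetic enolate formation and O-silylation; deprotonation occurs only at the methyl group, so the enol silane is regiodefined and the acetal sees no Lewis acid.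

**Step 5**
Reactants: 8 (3,3-dimethoxyprop-1-en-2-yl)oxy(trimethyl)silane
Product: 9 1-bromo-3,3-dimethoxypropan-2-one
Conditions: NBS, NaHCO3, THF, −78 → 0 °C
Reagents that add atoms: N-bromosuccinimide, O=C1CCC(=O)N1Br
Why: Electrophilic α-bromination of a silyl enol ether gives the mono-bromoketone without HBr, so the acetal survives and no polybromination occurs.

**Step 6**
Reactants: 9 1-bromo-3,3-dimethoxypropan-2-one
Product: 10 1-iodo-3,3-dimethoxypropan-2-one
Conditions: NaI, acetone, rt, dark; used crude
Reagents that add atoms: sodium iodide, [Na+].[I-]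
Why: Finkelstein halide exchange (SN2, driven by NaBr precipitation) converts the storable bromide into the more reactive iodide, so the union can run cold with a weak base.

**Step 7**
Reactants: 5 5-[(1R)-1-(tert-butyldimethylsilyloxy)ethyl]-2-hydroxybenzaldehyde; 10 1-iodo-3,3-dimethoxypropan-2-one
Product: 11 5-[(1R)-1-(tert-butyldimethylsilyloxy)ethyl]-2-(3,3-dimethoxy-2-oxopropoxy)benzaldehyde
Conditions: K2CO3, acetone, 0 °C → rt
Reagents that add atoms: none
Why: Williamson ether synthesis; the acidic salicylaldehyde phenol is alkylated by the α-iodoketone under conditions too mild for base-mediated aldol/dehydration (Rap–Stoermer) of the product.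

**Step 8**
Reactants: 11 5-[(1R)-1-(tert-butyldimethylsilyloxy)ethyl]-2-(3,3-dimethoxy-2-oxopropoxy)benzaldehyde
Product: 13 1-[(2S,3R)-5-[(1R)-1-(tert-butyldimethylsilyloxy)ethyl]-3-(triethylsilyloxy)-2,3-dihydro-1-benzofuran-2-yl]-2,2-dimethoxyethan-1-one, via free cis-aldol 12 (not isolated)
Conditions: L-proline (30 mol %), DMF, 4 °C; then imidazole, Et3SiCl, 0 °C
Reagents that add atoms: chlorotriethylsilane, CC[Si](CC)(CC)Cl
Why: Proline-catalysed intramolecular 5-enolexo aldol (List–Houk model); the enamine of the α-aryloxy ketone attacks the tethered aldehyde from the face carrying the carboxylic acid, whose hydrogen bond holds the aldehyde oxygen syn to the iminium carbon, so C2 (S) and C3 (R) form cis, and the sensitive β-hydroxy ketone is capped as its silyl ether in the same flask.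

**Step 9**
Reactants: 14 Cp2TiCl2 (titanocene dichloride)
Product: 15 Cp2TiMe2 (dimethyltitanocene)
Conditions: MeMgCl, toluene/THF, 0 °C
Reagents that add atoms: methylmagnesium chloride, C[Mg]Cl
Why: Salt metathesis of both Ti–Cl bonds with the Grignard reagent gives the methylenating reagent as a stable toluene/THF solution.

**Step 10**
Reactants: 13 1-[(2S,3R)-5-[(1R)-1-(tert-butyldimethylsilyloxy)ethyl]-3-(triethylsilyloxy)-2,3-dihydro-1-benzofuran-2-yl]-2,2-dimethoxyethan-1-one; 15 Cp2TiMe2
Product: 17 (2R,3R)-2-(3,3-dimethoxyprop-1-en-2-yl)-5-[(1R)-1-hydroxyethyl]-2,3-dihydro-1-benzofuran-3-ol, via bis-silyl ether alkene 16 (not isolated)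
Conditions: Cp2TiMe2 (3 equiv), toluene/THF, 65 °C, dark; then Bu4NF, THF, 0 °C → rt
Reagents that add atoms: none
Why: Petasis methylenation; thermally formed Cp2Ti=CH2 is non-basic and converts the hindered, enolisable ketone by [2+2] addition/cycloreversion without epimerising C2 or eliminating the β-silyloxy group, and fluoride then removes both silyl ethers with no stereocentre touched (the C2 descriptor changes from S to R only through the priority change).

**Step 11**
Reactants: 17 (2R,3R)-2-(3,3-dimethoxyprop-1-en-2-yl)-5-[(1R)-1-hydroxyethyl]-2,3-dihydro-1-benzofuran-3-ol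
Product: 18 (1R)-1-[(2R,3R)-2-(3,3-dimethoxyprop-1-en-2-yl)-3-(3-methylbutanoyloxy)-2,3-dihydro-1-benzofuran-5-yl]ethyl 3-methylbutanoate
Conditions: (iBuCO)2O, Et3N, DMAP (cat.), CH2Cl2, 0 °C → rt
Reagents that add atoms: 3-methylbutanoic (isovaleric) anhydride, CC(C)CC(=O)OC(=O)CC(C)C
Why: DMAP-catalysed acyl transfer esterifies both secondary alcohols with retention (C–O bonds untouched); it is done while the aldehyde is still an acetal, so no γ-lactol can form and no base-sensitive enal is present.

**Step 12**
Reactants: 18 (1R)-1-[(2R,3R)-2-(3,3-dimethoxyprop-1-en-2-yl)-3-(3-methylbutanoyloxy)-2,3-dihydro-1-benzofuran-5-yl]ethyl 3-methylbutanoate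
Product: 19 (1R)-1-[(2R,3R)-3-(3-methylbutanoyloxy)-2-(3-oxoprop-1-en-2-yl)-2,3-dihydro-1-benzofuran-5-yl]ethyl 3-methylbutanoate (CNP0316116.1)
Conditions: 10% aq. oxalic acid on SiO2, CH2Cl2, rt
Reagents that add atoms: water, O
Why: Acid-catalysed acetal hydrolysis; the allylic acetal ionises to a conjugated oxocarbenium ion under acid too mild to ionise either benzylic ester, so the enal is released with all three stereocentres intact.

**Compound list**
1 | 4-acetylphenyl acetate | CC(=O)c1ccc(OC(C)=O)cc1 | starting material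
2 | 4-[(1R)-1-hydroxyethyl]phenyl acetate | C[C@@H](O)c1ccc(OC(C)=O)cc1 | intermediate
3 | 4-[(1R)-1-(tert-butyldimethylsilyloxy)ethyl]phenyl acetate | C[C@@H](O[Si](C)(C)C(C)(C)C)c1ccc(OC(C)=O)cc1 | intermediate
4 | 4-[(1R)-1-(tert-butyldimethylsilyloxy)ethyl]phenol | C[C@@H](O[Si](C)(C)C(C)(C)C)c1ccc(O)cc1 | intermediate
5 | 5-[(1R)-1-(tert-butyldimethylsilyloxy)ethyl]-2-hydroxybenzaldehyde (fragment A) | C[C@@H](O[Si](C)(C)C(C)(C)C)c1ccc(O)c(C=O)c1 | intermediate
6 | 1,1-dimethoxypropan-2-one | CC(=O)C(OC)OC | starting material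
7 | lithium 3,3-dimethoxyprop-1-en-2-olate | [Li]OC(=C)C(OC)OC | intermediate
8 | (3,3-dimethoxyprop-1-en-2-yl)oxy(trimethyl)silane | C=C(O[Si](C)(C)C)C(OC)OC | intermediate
9 | 1-bromo-3,3-dimethoxypropan-2-one | BrCC(=O)C(OC)OC | intermediate
10 | 1-iodo-3,3-dimethoxypropan-2-one (fragment B) | ICC(=O)C(OC)OC | intermediate
11 | 5-[(1R)-1-(tert-butyldimethylsilyloxy)ethyl]-2-(3,3-dimethoxy-2-oxopropoxy)benzaldehyde | C[C@@H](O[Si](C)(C)C(C)(C)C)c1ccc(OCC(=O)C(OC)OC)c(C=O)c1 | intermediate
12 | 1-[(2S,3R)-5-[(1R)-1-(tert-butyldimethylsilyloxy)ethyl]-3-hydroxy-2,3-dihydro-1-benzofuran-2-yl]-2,2-dimethoxyethan-1-one (2,3-cis) | COC(OC)C(=O)[C@H]1Oc2ccc([C@@H](C)O[Si](C)(C)C(C)(C)C)cc2[C@H]1O | intermediate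
13 | 1-[(2S,3R)-5-[(1R)-1-(tert-butyldimethylsilyloxy)ethyl]-3-(triethylsilyloxy)-2,3-dihydro-1-benzofuran-2-yl]-2,2-dimethoxyethan-1-one | COC(OC)C(=O)[C@H]1Oc2ccc([C@@H](C)O[Si](C)(C)C(C)(C)C)cc2[C@H]1O[Si](CC)(CC)CC | intermediate
14 | Cp2TiCl2 (titanocene dichloride) | Cl[Ti](Cl)(C1C=CC=C1)C1C=CC=C1 | starting material
15 | Cp2TiMe2 (dimethyltitanocene) | C[Ti](C)(C1C=CC=C1)C1C=CC=C1 | intermediate
16 | tert-butyl{(1R)-1-[(2R,3R)-2-(3,3-dimethoxyprop-1-en-2-yl)-3-(triethylsilyloxy)-2,3-dihydro-1-benzofuran-5-yl]ethoxy}dimethylsilane | COC(OC)C(=C)[C@H]1Oc2ccc([C@@H](C)O[Si](C)(C)C(C)(C)C)cc2[C@H]1O[Si](CC)(CC)CC | intermediate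
17 | (2R,3R)-2-(3,3-dimethoxyprop-1-en-2-yl)-5-[(1R)-1-hydroxyethyl]-2,3-dihydro-1-benzofuran-3-ol | COC(OC)C(=C)[C@H]1Oc2ccc([C@@H](C)O)cc2[C@H]1O | intermediate
18 | (1R)-1-[(2R,3R)-2-(3,3-dimethoxyprop-1-en-2-yl)-3-(3-methylbutanoyloxy)-2,3-dihydro-1-benzofuran-5-yl]ethyl 3-methylbutanoate | COC(OC)C(=C)[C@H]1Oc2ccc([C@@H](C)OC(=O)CC(C)C)cc2[C@H]1OC(=O)CC(C)C | intermediate
19 | (1R)-1-[(2R,3R)-3-(3-methylbutanoyloxy)-2-(3-oxoprop-1-en-2-yl)-2,3-dihydro-1-benzofuran-5-yl]ethyl 3-methylbutanoate | C=C(C=O)[C@H]1Oc2ccc([C@@H](C)OC(=O)CC(C)C)cc2[C@H]1OC(=O)CC(C)C | target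

**Total step count:** 12.
**Longest linear sequence:** 8 steps (1, 2, 3, 7, 8, 10, 11, 12); the fragment B line (4, 5, 6, 7, 8, 10, 11, 12) is equally long, and the reagent branch (9, 10, 11, 12) is 4.

**Three steps most likely to fail**

Step 8 (aldol). The hindered keto acetal may form its enamine slowly, the β-hydroxy ketone may dehydrate to the aromatic benzofuran, and facial or cis control may be poorer than the model predicts. The fallback gives up amine catalysis and catalyst control. Setting out from 11, a soft-enolisation magnesium-enolate aldol with silyl trapping (MgBr2·OEt2, Et3N, Et3SiCl, EtOAc, rt) closes the ring through a chelated transition state and delivers the silylated cis-aldol directly. Because the (R)-benzylic centre is already in place, the product with the wrong ring configuration, the (2R,3S)-cis silyl aldol F1, is a diastereomer of 13 and is removed by preparative HPLC. The route is rejoined at 13.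

Step 10 (methylenation). The ketone is flanked by two branched, oxygenated carbons and has an acidic C2–H, so Cp2Ti=CH2 may only enolise it or epimerise C2. The fallback is a two-stage Peterson olefination. Setting out from 13, the organocerium reagent from Me3SiCH2MgCl and anhydrous CeCl3 (THF, −78 °C) adds to the carbonyl without enolisation to give the tertiary β-hydroxysilane F2 (either carbinol epimer serves). KH in THF at 0 °C then effects syn-elimination to the bis-silyl ether alkene 16, which is treated with Bu4NF as before. The route is rejoined at 16.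

Step 7 (union). Under carbonate the product 11 carries an acidic α-aryloxy ketone next to an aryl aldehyde and may cyclise prematurely to racemic aldol or benzofuran. The fallback keeps the ketone out of the basic step. Acrolein dimethyl acetal is epoxidised (mCPBA, CH2Cl2) to 2-(dimethoxymethyl)oxirane F3. Setting out from 5, the phenoxide opens F3 at its CH2 terminus (K2CO3, DMF, 70 °C) to give the hydroxy ether F4. Buffered Dess–Martin oxidation (NaHCO3, CH2Cl2) then gives the ketone under non-basic conditions. The route is rejoined at 11.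

**Further compounds**
F1 | step 8 | 1-[(2R,3S)-5-[(1R)-1-(tert-butyldimethylsilyloxy)ethyl]-3-(triethylsilyloxy)-2,3-dihydro-1-benzofuran-2-yl]-2,2-dimethoxyethan-1-one | COC(OC)C(=O)[C@@H]1Oc2ccc([C@@H](C)O[Si](C)(C)C(C)(C)C)cc2[C@@H]1O[Si](CC)(CC)CC
F2 | step 10 | 2-[(2S,3R)-5-[(1R)-1-(tert-butyldimethylsilyloxy)ethyl]-3-(triethylsilyloxy)-2,3-dihydro-1-benzofuran-2-yl]-1,1-dimethoxy-3-(trimethylsilyl)propan-2-ol (both carbinol epimers) | COC(OC)C(O)(C[Si](C)(C)C)[C@H]1Oc2ccc([C@@H](C)O[Si](C)(C)C(C)(C)C)cc2[C@H]1O[Si](CC)(CC)CC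
F3 | step 7 | 2-(dimethoxymethyl)oxirane (racemic) | COC(OC)C1CO1
F4 | step 7 | 5-[(1R)-1-(tert-butyldimethylsilyloxy)ethyl]-2-(2-hydroxy-3,3-dimethoxypropoxy)benzaldehyde (both carbinol epimers) | C[C@@H](O[Si](C)(C)C(C)(C)C)c1ccc(OCC(O)C(OC)OC)c(C=O)c1
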